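**Assumption:** germacrane numbering (C1–C15) is used for all intermediates, and the facial sense of the phosphoric-acid allylborations follows the usual model in which (R)-TRIP delivers the allyl group to the Re face of RCHO.

## Retrosynthetic overview

1. Target ⇐ C15 desilylation and C1=C10 epoxidation of a (1(10)Z,4Z)-germacradien-12,6-olide that already carries 3-OAc and 8-OAng.
2. Ten-membered ring ⇐ ring-closing metathesis (C1=C10, Z) of a diene that already contains the trans α-methylene-γ-butyrolactone.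
3. Lactone (C6–C7 and C6–O) ⇐ chiral Brønsted-acid-catalysed allylboration/lactonisation of a (Z)-enal (C1–C6, C15) with a 2-methoxycarbonyl allylboronate (C7–C14).
4. Enal ⇐ 2-butyne-1,4-diol (Red-Al/I2, formylation, phosphoric-acid allylboration sets C3). Boronate ⇐ methyl 4-oxobut-2-ynoate (phosphoric-acid methallylboration sets C8, then hydroalumination/borylmethylation).
5. Ring order: γ-lactone, then carbocycle, then epoxide.

## Route

Step 1
Reactants: 1 2-butyne-1,4-diol
Product: 2 4-((tert-butyldimethylsilyl)oxy)but-2-yn-1-ol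
Conditions: TBSCl (1 equiv), imidazole, THF, 0 °C → rt, diol in 3-fold excess
Reagents that add atoms: tert-butyldimethylsilyl chloride, CC(C)(C)[Si](C)(C)Cl
Why: Statistical mono-silylation of a symmetrical diol (silyl ether formation); excess diol suppresses the bis-ether.

Step 2
Reactants: 2 4-((tert-butyldimethylsilyl)oxy)but-2-yn-1-ol
Product: 4 (Z)-4-((tert-butyldimethylsilyl)oxy)-3-iodobut-2-en-1-ol, via sodium alkenylaluminate 3 (not isolated)
Conditions: Red-Al, THF, 0 °C → rt; then I2, −78 → 0 °C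
Reagents that add atoms: iodine, II
Why: Hydroxyl-directed trans-hydroalumination of the propargylic alcohol puts Al on the carbon distal to the free OH, and iodinolysis with retention gives the (Z)-iodide, which fixes the C4=C5 geometry (C6 cis to the future C3).

Step 3
Reactants: 4 (Z)-4-((tert-butyldimethylsilyl)oxy)-3-iodobut-2-en-1-ol
Product: 5 (Z)-tert-butyl((2-iodo-4-((triethylsilyl)oxy)but-2-en-1-yl)oxy)dimethylsilane
Conditions: TESCl, imidazole, CH2Cl2, 0 °C
Reagents that add atoms: chlorotriethylsilane, CC[Si](Cl)(CC)CC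
Why: Silyl ether formation; TES on O6 is chosen because a primary TES ether can later be oxidised directly next to the TBS ether.

Step 4
Reactants: 5 (Z)-tert-butyl((2-iodo-4-((triethylsilyl)oxy)but-2-en-1-yl)oxy)dimethylsilane
Product: 7 (Z)-2-(((tert-butyldimethylsilyl)oxy)methyl)-4-((triethylsilyl)oxy)but-2-enal, via alkenylmagnesium chloride 6 (not isolated)
Conditions: i-PrMgCl·LiCl, THF, −40 °C; then DMF, −40 → 0 °C; aq NH4Cl
Reagents that add atoms: N,N-dimethylformamide, CN(C)C=O
Why: Iodine–magnesium exchange proceeds with retention of olefin geometry and Bouveault-type formylation installs C3; the Grignard (not the lithium) reagent avoids retro-Brook silyl migration and β-elimination.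

Step 5
Reactants: 7 (Z)-2-(((tert-butyldimethylsilyl)oxy)methyl)-4-((triethylsilyl)oxy)but-2-enal; 8 allylboronic acid pinacol ester
Product: 10 (4S,5Z)-5-(((tert-butyldimethylsilyl)oxy)methyl)-7-((triethylsilyl)oxy)hepta-1,5-dien-4-ol, via pinacol borate 9 (not isolated)
Conditions: 8 (1.3 equiv), (S)-TRIP (5 mol %), 4 Å MS, toluene, −30 °C; aqueous work-up
Reagents that add atoms: none
Why: Chiral phosphoric-acid-catalysed allylboration through a closed chair transition state; (S)-TRIP directs the allyl group to the Si face of the enal and sets C3 as S, the first stereocentre of this fragment.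

Step 6
Reactants: 10 (4S,5Z)-5-(((tert-butyldimethylsilyl)oxy)methyl)-7-((triethylsilyl)oxy)hepta-1,5-dien-4-ol
Product: 11 (4S,5Z)-5-(((tert-butyldimethylsilyl)oxy)methyl)-7-((triethylsilyl)oxy)hepta-1,5-dien-4-yl acetate
Conditions: Ac2O, pyridine, DMAP (cat.), CH2Cl2, 0 °C → rt
Reagents that add atoms: acetic anhydride, CC(=O)OC(C)=O
Why: Acylation installs the C3 acetate of the target, which is carried unchanged to the end.

Step 7
Reactants: 11 (4S,5Z)-5-(((tert-butyldimethylsilyl)oxy)methyl)-7-((triethylsilyl)oxy)hepta-1,5-dien-4-yl acetate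
Product: 12 (2Z,4S)-3-(((tert-butyldimethylsilyl)oxy)methyl)-1-oxohepta-2,6-dien-4-yl acetate
Conditions: (COCl)2, DMSO, CH2Cl2, −78 → −30 °C; then Et3N, −78 → 0 °C; used at once
Reagents that add atoms: none
Why: Swern conditions convert a primary TES ether directly into the aldehyde while the TBS ether and acetate survive; the low temperature preserves the (Z)-enal.

Step 8
Reactants: 13 methyl 4-hydroxybut-2-ynoate
Product: 14 methyl 4-oxobut-2-ynoate
Conditions: activated MnO2 (excess), CH2Cl2, rt; filtered solution used directly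
Reagents that add atoms: none
Why: MnO2 oxidation of an activated (propargylic) alcohol to the ynal.

Step 9
Reactants: 14 methyl 4-oxobut-2-ynoate; 15 2-methylallylboronic acid pinacol ester
Product: 17 methyl (R)-4-hydroxy-6-methylhept-6-en-2-ynoate, via pinacol borate 16 (not isolated)
Conditions: 15 (1.2 equiv), (R)-TRIP (5 mol %), 4 Å MS, toluene, −45 °C; aqueous work-up
Reagents that add atoms: none
Why: Chiral phosphoric-acid-catalysed methallylboration (chair transition state); (R)-TRIP directs attack to the Re face of the ynal and sets C8 as R, and the low temperature holds back the uncatalysed background reaction.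

Step 10
Reactants: 17 methyl (R)-4-hydroxy-6-methylhept-6-en-2-ynoate
Product: 18 methyl (R)-6-methyl-4-((triethylsilyl)oxy)hept-6-en-2-ynoate
Conditions: TESCl, imidazole, DMAP (cat.), CH2Cl2, 0 °C
Reagents that add atoms: chlorotriethylsilane, CC[Si](Cl)(CC)CC
Why: Silyl ether formation; O8 must be a poor leaving group and must not lactonise onto the cis ester in the next two steps.

Step 11
Reactants: 18 methyl (R)-6-methyl-4-((triethylsilyl)oxy)hept-6-en-2-ynoate
Product: 20 methyl (R,Z)-6-methyl-2-((4,4,5,5-tetramethyl-1,3,2-dioxaborolan-2-yl)methyl)-4-((triethylsilyl)oxy)hepta-2,6-dienoate, via alkenylalane 19 (not isolated)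
Conditions: DIBAL-H (1.1 equiv), HMPA (2 equiv), THF, 0 °C; then ICH2Bpin (1.5 equiv), 0 °C → rt
Reagents that add atoms: 2-(iodomethyl)-4,4,5,5-tetramethyl-1,3,2-dioxaborolane, CC1(C)OB(CI)OC1(C)C
Why: DIBAL–HMPA effects syn conjugate hydroalumination of the ynoate (H to C7, Al to C11) and alkylation of the α-alumino enoate with the iodomethylboronate occurs with retention, giving the allylboronate with C8 cis to the ester and trans to CH2B.

Step 12
Reactants: 12 (2Z,4S)-3-(((tert-butyldimethylsilyl)oxy)methyl)-1-oxohepta-2,6-dien-4-yl acetate; 20 methyl (R,Z)-6-methyl-2-((4,4,5,5-tetramethyl-1,3,2-dioxaborolan-2-yl)methyl)-4-((triethylsilyl)oxy)hepta-2,6-dienoate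
Product: 22 (1Z,3S)-2-(((tert-butyldimethylsilyl)oxy)methyl)-1-[(2R,3S)-4-methylene-3-[(1R)-3-methyl-1-((triethylsilyl)oxy)but-3-en-1-yl]-5-oxotetrahydrofuran-2-yl]hexa-1,5-dien-3-yl acetate (6,7-trans lactone), via borate ester 21 (not isolated)
Conditions: (S)-TRIP-derived N-triflylphosphoramide (10 mol %), 4 Å MS, toluene, −20 °C → rt; 20 (1.3 equiv)
Reagents that add atoms: none
Why: Proposed new method: a chiral N-triflylphosphoramide activates the sluggish 2-methoxycarbonyl allylboronate by hydrogen-bonding a boronate oxygen while its P=O holds the formyl H, so addition runs through a closed chair (type I allylboration) in which the boronate geometry (C8 trans to CH2B) enforces the 6,7-anti relationship (trans lactone after the borate closes onto the ester) and the (S)-catalyst selects the Si face of the enal to give the C6/C7 configuration of the target, overriding the weak bias of C8; the closest known reactions are phosphoric-acid-catalysed allyl- and crotylboration of aldehydes and triflic-acid- or Sc(OTf)3-catalysed additions of 2-alkoxycarbonyl allylboronates that give α-methylene-γ-butyrolactones.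

Step 13
Reactants: 22 6,7-trans lactone with 8-OTES
Product: 23 (1Z,3S)-2-(((tert-butyldimethylsilyl)oxy)methyl)-1-[(2R,3R)-3-[(1R)-1-hydroxy-3-methylbut-3-en-1-yl]-4-methylene-5-oxotetrahydrofuran-2-yl]hexa-1,5-dien-3-yl acetate
Conditions: PPTS (0.2 equiv), MeOH/CH2Cl2, 0 °C
Reagents that add atoms: none
Why: Mild acidic methanolysis removes the TES ether much faster than the primary TBS ether and does not trigger translactonisation.

Step 14
Reactants: 23 C8 alcohol; 24 angelic acid ((Z)-2-methylbut-2-enoic acid)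
Product: 26 8-O-angelate of 23, via mixed anhydride 25 (not isolated)
Conditions: 24, 2,4,6-trichlorobenzoyl chloride, Et3N, toluene, rt; then 23, 75 °C (no DMAP)
Reagents that add atoms: none
Why: Yamaguchi-type mixed-anhydride esterification; leaving out nucleophilic catalysts avoids angelate-to-tiglate isomerisation.

Step 15
Reactants: 26 diene angelate
Product: 27 (3S,6R,7R,8R)-3-acetoxy-8-angeloyloxy-15-((tert-butyldimethylsilyl)oxy)germacra-1(10)Z,4Z,11(13)-trien-12,6-olide
Conditions: Grubbs II (15 mol %), 1,4-benzoquinone (cat.), toluene (1 mM), 80 °C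
Reagents that add atoms: none
Why: Ring-closing metathesis between the terminal vinyl and the methallyl group; the ten-membered ring forms as the less strained Z (cis) cycloalkene, which is the geometry needed, and the trisubstituted and electron-poor olefins stay inert.

Step 16
Reactants: 27 macrocyclic triene
Product: 28 (1R,3S,6R,7R,8R,10S)-3-acetoxy-8-angeloyloxy-15-((tert-butyldimethylsilyl)oxy)-1,10-epoxygermacra-4Z,11(13)-dien-12,6-olide
Conditions: m-CPBA, NaHCO3, CH2Cl2, 0 °C
Reagents that add atoms: 3-chloroperbenzoic acid, OOC(=O)c1cccc(Cl)c1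
Why: Prilezhaev epoxidation picks the only electron-rich olefin and is stereospecific (Z-olefin gives the cis-epoxide); attack from the outer face of the cis-cyclodecene, anti to the transannular lactone, is expected to give 1R,10S but is not secured.

Step 17
Reactants: 28 epoxide
Product: 29 (1R,3S,6R,7R,8R,10S)-3-acetoxy-8-angeloyloxy-1,10-epoxy-15-hydroxygermacra-4Z,11(13)-dien-12,6-olide (target, CNP0162483.1)
Conditions: HF·pyridine, pyridine, THF, 0 °C
Reagents that add atoms: none
Why: Buffered fluoride desilylation frees the primary C15 alcohol without opening the epoxide or moving the neighbouring acetate.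

## Compound list

1 | 2-butyne-1,4-diol | OCC#CCO | starting material
2 | 4-((tert-butyldimethylsilyl)oxy)but-2-yn-1-ol | CC(C)(C)[Si](C)(C)OCC#CCO | intermediate
3 | sodium 2,2-bis(2-methoxyethoxy)-3-(((tert-butyldimethylsilyl)oxy)methyl)-2,5-dihydro-1,2-oxaaluminol-2-uide | [Na+].COCCO[Al-]1(OCCOC)OCC=C1CO[Si](C)(C)C(C)(C)C | intermediate
4 | (Z)-4-((tert-butyldimethylsilyl)oxy)-3-iodobut-2-en-1-ol | OC/C=C(\I)CO[Si](C)(C)C(C)(C)C | intermediate
5 | (Z)-tert-butyl((2-iodo-4-((triethylsilyl)oxy)but-2-en-1-yl)oxy)dimethylsilane | CC[Si](CC)(CC)OC/C=C(\I)CO[Si](C)(C)C(C)(C)C | intermediate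
6 | alkenylmagnesium chloride from 5 (Mg in place of I, geometry retained) | CC[Si](CC)(CC)OC/C=C(\[Mg]Cl)CO[Si](C)(C)C(C)(C)C | intermediate
7 | (Z)-2-(((tert-butyldimethylsilyl)oxy)methyl)-4-((triethylsilyl)oxy)but-2-enal | CC[Si](CC)(CC)OC/C=C(\C=O)CO[Si](C)(C)C(C)(C)C | intermediate
8 | allylboronic acid pinacol ester | C=CCB1OC(C)(C)C(C)(C)O1 | starting material
9 | pinacol borate of alcohol 10 | CC[Si](CC)(CC)OC/C=C(/CO[Si](C)(C)C(C)(C)C)[C@@H](OB1OC(C)(C)C(C)(C)O1)CC=C | intermediate
10 | (4S,5Z)-5-(((tert-butyldimethylsilyl)oxy)methyl)-7-((triethylsilyl)oxy)hepta-1,5-dien-4-ol | CC[Si](CC)(CC)OC/C=C(/CO[Si](C)(C)C(C)(C)C)[C@@H](O)CC=C | intermediate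
11 | (4S,5Z)-5-(((tert-butyldimethylsilyl)oxy)methyl)-7-((triethylsilyl)oxy)hepta-1,5-dien-4-yl acetate | CC[Si](CC)(CC)OC/C=C(/CO[Si](C)(C)C(C)(C)C)[C@@H](OC(C)=O)CC=C | intermediate
12 | (2Z,4S)-3-(((tert-butyldimethylsilyl)oxy)methyl)-1-oxohepta-2,6-dien-4-yl acetate | O=C/C=C(/CO[Si](C)(C)C(C)(C)C)[C@@H](OC(C)=O)CC=C | intermediate
13 | methyl 4-hydroxybut-2-ynoate | COC(=O)C#CCO | starting material
14 | methyl 4-oxobut-2-ynoate | COC(=O)C#CC=O | intermediate
15 | 2-methylallylboronic acid pinacol ester | C=C(C)CB1OC(C)(C)C(C)(C)O1 | starting material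
16 | pinacol borate of alcohol 17 | C=C(C)C[C@@H](OB1OC(C)(C)C(C)(C)O1)C#CC(=O)OC | intermediate
17 | methyl (R)-4-hydroxy-6-methylhept-6-en-2-ynoate | C=C(C)C[C@@H](O)C#CC(=O)OC | intermediate
18 | methyl (R)-6-methyl-4-((triethylsilyl)oxy)hept-6-en-2-ynoate | C=C(C)C[C@@H](O[Si](CC)(CC)CC)C#CC(=O)OC | intermediate
19 | methyl (R)-2-(diisobutylalumanyl)-6-methyl-4-((triethylsilyl)oxy)hepta-2,6-dienoate (ester cis to C8) | C=C(C)C[C@@H](O[Si](CC)(CC)CC)/C=C(/[Al](CC(C)C)CC(C)C)C(=O)OC | intermediate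
20 | methyl (R,Z)-6-methyl-2-((4,4,5,5-tetramethyl-1,3,2-dioxaborolan-2-yl)methyl)-4-((triethylsilyl)oxy)hepta-2,6-dienoate | C=C(C)C[C@@H](O[Si](CC)(CC)CC)/C=C(/CB1OC(C)(C)C(C)(C)O1)C(=O)OC | intermediate
21 | open-chain 6,7-anti adduct: methyl 2-methylene ester with O6 as pinacol borate | COC(=O)C(=C)[C@@H]([C@H](OB1OC(C)(C)C(C)(C)O1)/C=C(/CO[Si](C)(C)C(C)(C)C)[C@@H](OC(C)=O)CC=C)[C@H](O[Si](CC)(CC)CC)CC(C)=C | intermediate
22 | 6,7-trans α-methylene-γ-butyrolactone with 3-OAc, 8-OTES, 15-OTBS, C1 vinyl and C10 methallyl (name in step 12) | C=C1C(=O)O[C@H](/C=C(/CO[Si](C)(C)C(C)(C)C)[C@@H](OC(C)=O)CC=C)[C@H]1[C@H](O[Si](CC)(CC)CC)CC(C)=C | intermediate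
23 | C8 alcohol of 22 (name in step 13) | C=C1C(=O)O[C@H](/C=C(/CO[Si](C)(C)C(C)(C)C)[C@@H](OC(C)=O)CC=C)[C@H]1[C@H](O)CC(C)=C | intermediate
24 | angelic acid, (Z)-2-methylbut-2-enoic acid | C/C=C(/C)C(=O)O | starting material
25 | angelic 2,4,6-trichlorobenzoic anhydride | C/C=C(/C)C(=O)OC(=O)c1c(Cl)cc(Cl)cc1Cl | intermediate
26 | 8-O-angelate of 23 (acyclic diene lactone) | C=C1C(=O)O[C@H](/C=C(/CO[Si](C)(C)C(C)(C)C)[C@@H](OC(C)=O)CC=C)[C@H]1[C@H](OC(=O)/C(C)=C\C)CC(C)=C | intermediate
27 | (3S,6R,7R,8R)-3-acetoxy-8-angeloyloxy-15-((tert-butyldimethylsilyl)oxy)germacra-1(10)Z,4Z,11(13)-trien-12,6-olide | C=C1C(=O)O[C@@H]2/C=C(/CO[Si](C)(C)C(C)(C)C)[C@@H](OC(C)=O)C/C=C(/C)C[C@@H](OC(=O)/C(C)=C\C)[C@@H]12 | intermediate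
28 | (1R,3S,6R,7R,8R,10S)-3-acetoxy-8-angeloyloxy-15-((tert-butyldimethylsilyl)oxy)-1,10-epoxygermacra-4Z,11(13)-dien-12,6-olide | C=C1C(=O)O[C@@H]2/C=C(/CO[Si](C)(C)C(C)(C)C)[C@@H](OC(C)=O)C[C@H]3O[C@@]3(C)C[C@@H](OC(=O)/C(C)=C\C)[C@@H]12 | intermediate
29 | (1R,3S,6R,7R,8R,10S)-3-acetoxy-8-angeloyloxy-1,10-epoxy-15-hydroxygermacra-4Z,11(13)-dien-12,6-olide | C=C1C(=O)O[C@@H]2/C=C(/CO)[C@@H](OC(C)=O)C[C@H]3O[C@@]3(C)C[C@@H](OC(=O)/C(C)=C\C)[C@@H]12 | target

## Step count and risks

Total steps: 17. Longest linear sequence: 13 (steps 1–7, then 12–17).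

**Step 12 (proposed new allylboration/lactonisation).** The acid may be too weak or too harsh for the silyl ethers, or catalyst control may not override the C8 bias. The fallback uses auxiliary control on boron instead of catalyst control. It sets out from 18: after the same DIBAL–HMPA hydroalumination (alane 19), the iodomethylboronate of Hoffmann's camphor-derived diol (3-endo-phenyl-2-exo,3-exo-bornanediol) is used in place of ICH2Bpin and gives the chiral allylboronate F1. The diol antipode is the one the established model assigns to Si-face addition; it is drawn here for the diol from (1R)-camphor. Sc(OTf)3 (10 mol %, CH2Cl2, −78 °C) then promotes addition of F1 to aldehyde 12 through the same chair, giving the borate F2, which lactonises on mild acid work-up. The fallback comes back at 22. Sc(OTf)3 activation of 2-alkoxycarbonyl allylboronates and camphor-diol-controlled allylboration are both established chemistry.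

**Step 15 (ring-closing metathesis to the ten-membered ring).** Oligomerisation or failure to close onto the 1,1-disubstituted olefin is possible. The fallback inverts the order of ring formation: the Z-olefin is made in a small ring and the carbocycle is closed at C6–C7. It sets out from 10.
- Esterification with 3-methylbut-3-enoic acid (DIC, DMAP cat.) gives the diene ester F3.
- RCM (Grubbs II, CH2Cl2, 40 °C) gives the seven-membered lactone F4, in which the trisubstituted olefin can only be Z.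
- Lithium methyl propiolate (BF3·OEt2, THF, −78 °C) opens the lactone to the hydroxy ynone F5, and Ac2O/pyridine gives the acetate F6.
- CBS reduction (catalyst antipode chosen for 8R) gives the propargylic alcohol F7, and TESCl gives the silyl ether F8.
- Hydroalumination/borylmethylation as in step 11 gives, through the alane F9, the allylboronate F10.
- Swern oxidation of the primary TES ether as in step 7 gives the aldehyde F11.
- Intramolecular allylboration/lactonisation (Sc(OTf)3 or the step-12 acid, 1 mM) gives, through the borate F12, the macrocyclic lactone F13.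
- PPTS/MeOH gives the alcohol F14, and angeloylation as in step 14 returns to 27.

**Step 16 (face of epoxidation).** The peracid may attack the other face of C1=C10. The fallback reaches the epoxide from the opposite face through a halohydrin. It sets out from 27: NBS in THF/H2O at 0 °C forms the bromonium ion on the face the peracid would use, and water opens it at the tertiary C10 to give the bromohydrin F15. DBU in CH2Cl2 then closes the epoxide by displacing bromide at C1 with inversion. The fallback comes back at 28.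

## Further compounds

F1 | step 12 | methyl (R,Z)-6-methyl-4-((triethylsilyl)oxy)-2-(boronatomethyl)hepta-2,6-dienoate as the cyclic boronate of 3-endo-phenyl-2-exo,3-exo-bornanediol | C[C@@]12CC[C@@H](C1(C)C)[C@@]3(c4ccccc4)OB(C/C(C(=O)OC)=C/[C@H](O[Si](CC)(CC)CC)CC(C)=C)O[C@@H]23
F2 | step 12 | open-chain 6,7-anti adduct with O6 bound to the camphor-diol borate | C[C@@]12CC[C@@H](C1(C)C)[C@@]3(c4ccccc4)OB(O[C@H](/C=C(/CO[Si](C)(C)C(C)(C)C)[C@@H](OC(C)=O)CC=C)[C@H](C(=C)C(=O)OC)[C@H](O[Si](CC)(CC)CC)CC(C)=C)O[C@@H]23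
F3 | step 15 | 3-methylbut-3-enoate ester of alcohol 10 | CC[Si](CC)(CC)OC/C=C(/CO[Si](C)(C)C(C)(C)C)[C@@H](OC(=O)CC(C)=C)CC=C
F4 | step 15 | (S)-7-substituted 4-methyl-4,7-dihydrooxepin-2(3H)-one (seven-membered lactone, C8 as carbonyl) | CC[Si](CC)(CC)OC/C=C(/CO[Si](C)(C)C(C)(C)C)[C@@H]1CC=C(C)CC(=O)O1
F5 | step 15 | C3-hydroxy C8-ynone methyl ester with 1(10)Z olefin | CC[Si](CC)(CC)OC/C=C(/CO[Si](C)(C)C(C)(C)C)[C@@H](O)C/C=C(/C)CC(=O)C#CC(=O)OC
F6 | step 15 | C3 acetate of F5 | CC[Si](CC)(CC)OC/C=C(/CO[Si](C)(C)C(C)(C)C)[C@@H](OC(C)=O)C/C=C(/C)CC(=O)C#CC(=O)OC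
F7 | step 15 | (8R)-propargylic alcohol from F6 | CC[Si](CC)(CC)OC/C=C(/CO[Si](C)(C)C(C)(C)C)[C@@H](OC(C)=O)C/C=C(/C)C[C@@H](O)C#CC(=O)OC
F8 | step 15 | 8-O-TES ether of F7 | CC[Si](CC)(CC)OC/C=C(/CO[Si](C)(C)C(C)(C)C)[C@@H](OC(C)=O)C/C=C(/C)C[C@@H](O[Si](CC)(CC)CC)C#CC(=O)OC
F9 | step 15 | α-(diisobutylalumanyl) enoate from F8 | CC[Si](CC)(CC)OC/C=C(/CO[Si](C)(C)C(C)(C)C)[C@@H](OC(C)=O)C/C=C(/C)C[C@@H](O[Si](CC)(CC)CC)/C=C(/[Al](CC(C)C)CC(C)C)C(=O)OC
F10 | step 15 | full-chain allylboronate with O6-TES | CC[Si](CC)(CC)OC/C=C(/CO[Si](C)(C)C(C)(C)C)[C@@H](OC(C)=O)C/C=C(/C)C[C@@H](O[Si](CC)(CC)CC)/C=C(/CB1OC(C)(C)C(C)(C)O1)C(=O)OC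
F11 | step 15 | full-chain (Z)-enal allylboronate | O=C/C=C(/CO[Si](C)(C)C(C)(C)C)[C@@H](OC(C)=O)C/C=C(/C)C[C@@H](O[Si](CC)(CC)CC)/C=C(/CB1OC(C)(C)C(C)(C)O1)C(=O)OC
F12 | step 15 | ten-membered carbocyclic borate before lactonisation | COC(=O)C(=C)[C@H]1[C@H](OB2OC(C)(C)C(C)(C)O2)/C=C(/CO[Si](C)(C)C(C)(C)C)[C@@H](OC(C)=O)C/C=C(/C)C[C@H]1O[Si](CC)(CC)CC
F13 | step 15 | 8-O-TES analogue of macrocycle 27 | C=C1C(=O)O[C@@H]2/C=C(/CO[Si](C)(C)C(C)(C)C)[C@@H](OC(C)=O)C/C=C(/C)C[C@@H](O[Si](CC)(CC)CC)[C@@H]12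
F14 | step 15 | 8-hydroxy analogue of macrocycle 27 | C=C1C(=O)O[C@@H]2/C=C(/CO[Si](C)(C)C(C)(C)C)[C@@H](OC(C)=O)C/C=C(/C)C[C@@H](O)[C@@H]12
F15 | step 16 | 1-bromo-10-hydroxy bromohydrin of 27 (Br and OH anti) | C=C1C(=O)O[C@@H]2/C=C(/CO[Si](C)(C)C(C)(C)C)[C@@H](OC(C)=O)C[C@H](Br)[C@](O)(C)C[C@@H](OC(=O)/C(C)=C\C)[C@@H]12
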